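**A direct plan and its weak points**

A direct plan would buy both ring systems and join them at the aryl–CH2 bond.
Corey–Bakshi–Shibata reduction of 2,4,4-trimethylcyclohex-2-enone and phosphorylation would give allylic phosphate A1.
A copper-catalysed anti-SN2′ transfer of CH2Bpin would turn A1 into the α-cyclogeranylmethyl boronate A2.
Kaempferol would go through MOM protection, C6 iodination and a second MOM protection to iodide A3; B-alkyl Suzuki coupling of A2 with A3 and acid would finish.
Weakest would be the SN2′ borylmethylation: it must deliver a bulky alkylcopper to an alkene carbon next to CMe2, has no precedent on so hindered a cyclic phosphate, and is the only source of the stereocentre, so any SN2 or syn leakage is lost ee.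
Next would be the sp3–sp2 Suzuki coupling of a β-branched primary boronate with a di-ortho-alkoxy aryl iodide, run on both fully elaborated halves, where slow transmetalation invites protodeboronation and hydrodeiodination.
Third, the MOM/iodination/MOM sequence on kaempferol would spend three steps without adding skeletal complexity.

**Plan of the new route**

Numbering: flavonol atoms as usual (rings A, C, B); cyclohexene ring D is C1″ (stereocentre), C2″(Me)=C3″, C4″, C5″, C6″ (CMe2).
Cuts, last bond first: ring C at O1–C2 with C3–OH (Algar–Flynn–Oyamada) and at the chalcone C=C; ring D at C2″=C3″ (ring-closing metathesis); then the hindered C1″–C6″ bond (Claisen rearrangement).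
Enabling feature: C1″ lies between quaternary C6″ and the C2″=C3″ double bond, so C6″–C1″–C2″=C3″ is the γ,δ-unsaturated carbonyl array of a Claisen product once one methyl on C6″ is written as CHO.
Because C6″ ends as CMe2, enol ether geometry and the C6″ epimer ratio do not matter, and the carbinol carbon that relays chirality to C1″ is expelled as but-1-ene when ring D closes.
Rings arise in the order A (phloroglucinol), D (step 8), C (step 13), with ring B brought in by an aldehyde; O1 is marked from step 2 by a silyl group para to the side chain, so only the 6-substituted flavonol can form.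
No SN2′ at a neopentyl carbon, no late sp3–sp2 coupling and no protecting-group shuffle occur: the aryl–CH2 bond is made first on a symmetric aryllithium and the MOM groups are put on once.

Key step: step 7

Remark: hex-1-en-5-yne, 2-methylprop-2-enal, 4-(methoxymethoxy)benzaldehyde and (+)-MIB [(2R)-3-exo-morpholinoisoborneol] are taken as purchasable. The descriptor at C1″ changes along the route (3S in 12, 2S in 13 and 14, 1R from 15 on) only because neighbour priorities change; the spatial arrangement is the same throughout.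

**Route**

Step 1
Reactants: 1 phloroglucinol (benzene-1,3,5-triol)
Product: 2 3,5-bis(methoxymethoxy)phenol
Conditions: MOMCl (2.0 equiv), iPr2NEt (2.2 equiv), DMF, 0 °C to rt; chromatography
Reagents that add atoms: chloromethyl methyl ether, COCCl
Why: Williamson-type O-alkylation of two of the three equivalent phenols under stoichiometric control, the bis-ether being separated from mono- and tris-ethers, which leaves one phenol free as the future O1.

Step 2
Reactants: 2 3,5-bis(methoxymethoxy)phenol
Product: 3 [3,5-bis(methoxymethoxy)phenoxy]tri(propan-2-yl)silane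
Conditions: TIPSCl (1.2 equiv), imidazole (2.5 equiv), DMF, rt
Reagents that add atoms: chlorotri(propan-2-yl)silane, CC(C)[Si](Cl)(C(C)C)C(C)C
Why: Imidazole-assisted O-silylation marks O1 with a bulky group that does not direct lithiation and that is lost later under hot hydroxide.

Step 3
Reactants: 3 [3,5-bis(methoxymethoxy)phenoxy]tri(propan-2-yl)silane
Product: 5 [3,5-bis(methoxymethoxy)-4-(prop-2-en-1-yl)phenoxy]tri(propan-2-yl)silane, via aryllithium 4 (not isolated)
Conditions: n-BuLi (1.1 equiv), THF, 0 °C; then CuBr·SMe2 (5 mol %), allyl bromide (1.5 equiv), −78 to 0 °C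
Reagents that add atoms: allyl bromide, C=CCBr
Why: Directed ortho-metalation removes the one hydrogen flanked by two chelating OMOM groups (the future C6), the positions next to the bulky OTIPS stay untouched, and copper-assisted allylation of the aryllithium makes the aryl–CH2 bond on a simple symmetric arene.

Step 4
Reactants: 5 [3,5-bis(methoxymethoxy)-4-(prop-2-en-1-yl)phenoxy]tri(propan-2-yl)silane
Product: 6 (2E)-4-[2,6-bis(methoxymethoxy)-4-{[tri(propan-2-yl)silyl]oxy}phenyl]-2-methylbut-2-enal
Conditions: 2-methylprop-2-enal (5 equiv), second-generation Hoveyda–Grubbs catalyst RuCl2(=CH-C6H4-2-OiPr)(H2IMes) (3 mol %), 1,4-benzoquinone (10 mol %), CH2Cl2, 40 °C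
Reagents that add atoms: 2-methylprop-2-enal (methacrolein), CC(=C)C=O
Why: Olefin cross-metathesis of a terminal alkene with a 1,1-disubstituted enal that does not homodimerise should give the trisubstituted enal under thermodynamic control as the (E)-isomer, benzoquinone suppressing isomerisation of the allylarene.

Step 5
Reactants: 6 (2E)-4-[2,6-bis(methoxymethoxy)-4-{[tri(propan-2-yl)silyl]oxy}phenyl]-2-methylbut-2-enal
Product: 7 (3R,4E)-6-[2,6-bis(methoxymethoxy)-4-{[tri(propan-2-yl)silyl]oxy}phenyl]-4-methylhex-4-en-3-ol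
Conditions: Et2Zn (2.0 equiv, 1 M in hexanes), (+)-MIB (4 mol %), toluene, 0 °C; aq. NH4Cl
Reagents that add atoms: diethylzinc, CC[Zn]CC
Why: Amino-alcohol-catalysed enantioselective addition of diethylzinc to an aldehyde, in which the zinc aminoalkoxide of (+)-MIB should deliver ethyl to the Re face (mirror image of the (S)-selective addition its enantiomer gives with aryl and alkenyl aldehydes) and so set the (3R) carbinol that will relay chirality.

Step 6
Reactants: 8 hex-1-en-5-yne
Product: 10 (1E)-1-iodo-2-methylhexa-1,5-diene, via alkenylalane 9 (not isolated)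
Conditions: Me3Al (2.0 equiv), Cp2ZrCl2 (20 mol %), CH2Cl2, 0 °C to rt; then I2 (1.2 equiv), THF, −30 to 0 °C
Reagents that add atoms: trimethylaluminium, C[Al](C)C; iodine, II
Why: Zirconium-catalysed syn-carboalumination of the terminal alkyne (methyl to the internal carbon, the isolated alkene not reacting) and iodinolysis of the alkenyl–aluminium bond with retention give the (E)-iodide, whose geometry is of no consequence later.

Step 7
Reactants: 7 (3R,4E)-6-[2,6-bis(methoxymethoxy)-4-{[tri(propan-2-yl)silyl]oxy}phenyl]-4-methylhex-4-en-3-ol; 10 (1E)-1-iodo-2-methylhexa-1,5-diene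
Product: 12 (3S,4E)-3-{[2,6-bis(methoxymethoxy)-4-{[tri(propan-2-yl)silyl]oxy}phenyl]methyl}-2-(but-3-en-1-yl)-2,4-dimethylhept-4-enal (both C2 epimers), via allyl vinyl ether 11 (not isolated)
Conditions: 10 (1.5 equiv), CuI (10 mol %), 3,4,7,8-tetramethyl-1,10-phenanthroline (20 mol %), Cs2CO3 (2.0 equiv), o-xylene, 120 °C, Ar
Reagents that add atoms: none
Why: Domino Ullmann-type C–O coupling and Claisen rearrangement, a known copper-catalysed reaction of allylic alcohols with vinyl iodides: the caesium alkoxide of 7 is vinylated at copper with retention of the iodide geometry to allyl vinyl ether 11, which at 120 °C undergoes the [3,3]-sigmatropic shift. The shift forms the most hindered bond of the target, C1″–C6″ (tertiary next to quaternary), inside a six-membered chair transition state instead of by intermolecular attack on a neopentyl carbon; no ring is closed in this step. The new stereocentre C1″ (C3 of 12) is controlled by the carbinol centre of 7: with the ethyl group and the (E)-CH2Ar group both equatorial, the enol ether carbon adds to the face of the allyl unit from which oxygen departs, so (3R,4E)-7 should give the (3S) centre of 12, which is the (1R) centre of the target, together with an (E)-C(Me)=CHEt alkene. The quaternary carbon C2 of 12 forms as a mixture of epimers from either enol ether geometry, but the mixture converges because that carbon ends as CMe2. The step needs chair over boat and equatorial over axial ethyl (secured by the acyclic substrate and the 1,3-diaxial strain of the axial alternative) and a geometrically pure alkene in 7 (secured by the thermodynamic cross-metathesis), since every (Z) or axial-ethyl leak becomes the wrong enantiomer. The aldehyde carbon is α-quaternary, cannot enolise, and is reduced to the second methyl in step 9.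

Step 8
Reactants: 12 (3S,4E)-3-{[2,6-bis(methoxymethoxy)-4-{[tri(propan-2-yl)silyl]oxy}phenyl]methyl}-2-(but-3-en-1-yl)-2,4-dimethylhept-4-enal
Product: 13 (2S)-2-{[2,6-bis(methoxymethoxy)-4-{[tri(propan-2-yl)silyl]oxy}phenyl]methyl}-1,3-dimethylcyclohex-3-ene-1-carbaldehyde (both C1 epimers)
Conditions: second-generation Hoveyda–Grubbs catalyst RuCl2(=CH-C6H4-2-OiPr)(H2IMes) (5 mol %), toluene (5 mM), 80 °C, Ar sparge
Reagents that add atoms: none
Why: Ring-closing metathesis in which the alkylidene forms at the unhindered terminal vinyl group and closes ring D onto the trisubstituted alkene (helped by the fully substituted C6″), releasing but-1-ene, so the ethyl-bearing carbon that carried the chirality is excised and C2″=C3″ is placed without regiochemical ambiguity while C1″ is untouched.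

Step 9
Reactants: 13 (2S)-2-{[2,6-bis(methoxymethoxy)-4-{[tri(propan-2-yl)silyl]oxy}phenyl]methyl}-1,3-dimethylcyclohex-3-ene-1-carbaldehyde
Product: 15 3,5-bis(methoxymethoxy)-4-{[(1R)-2,6,6-trimethylcyclohex-2-en-1-yl]methyl}phenol, via hydrazone 14 (not isolated)
Conditions: N2H4·H2O (10 equiv), diethylene glycol, 130 °C; then KOH (10 equiv), 195 °C, N2; aq. NH4Cl
Reagents that add atoms: none
Why: Wolff–Kishner reduction (Huang–Minlon procedure) of the non-enolisable neopentyl aldehyde gives the second methyl on C6″, the isolated trisubstituted alkene and the MOM acetals being inert to base, and the hot hydroxide should cleave the aryl silyl ether so that the O1 phenol is freed in the same operation.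

Step 10
Reactants: 15 3,5-bis(methoxymethoxy)-4-{[(1R)-2,6,6-trimethylcyclohex-2-en-1-yl]methyl}phenol
Product: 16 2-bromo-3,5-bis(methoxymethoxy)-4-{[(1R)-2,6,6-trimethylcyclohex-2-en-1-yl]methyl}phenol
Conditions: NBS (1.0 equiv), CH2Cl2, −78 °C, dark
Reagents that add atoms: N-bromosuccinimide, O=C1CCC(=O)N1Br
Why: Electrophilic aromatic bromination of a very electron-rich phenol at −78 °C should be far faster than attack on the hindered alkene, and since the para position carries the side chain and the two ortho positions are equivalent, one equivalent can only give the bromide at the future C4a.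

Step 11
Reactants: 16 2-bromo-3,5-bis(methoxymethoxy)-4-{[(1R)-2,6,6-trimethylcyclohex-2-en-1-yl]methyl}phenol
Product: 18 1-[6-hydroxy-2,4-bis(methoxymethoxy)-3-{[(1R)-2,6,6-trimethylcyclohex-2-en-1-yl]methyl}phenyl]ethan-1-one, via dilithio phenoxide 17 (not isolated)
Conditions: n-BuLi (2.2 equiv), THF, −78 °C; then MeC(O)N(OMe)Me (1.5 equiv), −78 to 0 °C; aq. NH4Cl
Reagents that add atoms: N-methoxy-N-methylacetamide, CON(C)C(C)=O
Why: Deprotonation of the phenol and bromine–lithium exchange give the ortho-lithiated phenoxide, which the Weinreb amide acylates through a stable chelated tetrahedral adduct (no over-addition) to the ortho-hydroxy ketone whose free hydroxyl is the one next to the ring C–H.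

Step 12
Reactants: 18 1-[6-hydroxy-2,4-bis(methoxymethoxy)-3-{[(1R)-2,6,6-trimethylcyclohex-2-en-1-yl]methyl}phenyl]ethan-1-one; 19 4-(methoxymethoxy)benzaldehyde
Product: 20 (2E)-1-[6-hydroxy-2,4-bis(methoxymethoxy)-3-{[(1R)-2,6,6-trimethylcyclohex-2-en-1-yl]methyl}phenyl]-3-[4-(methoxymethoxy)phenyl]prop-2-en-1-one
Conditions: 19 (1.2 equiv), KOH (50% aq., 10 equiv), EtOH, rt
Reagents that add atoms: none
Why: Claisen–Schmidt condensation of the methyl ketone enolate with the non-enolisable aldehyde and E1cB dehydration give the (E)-chalcone, MOM ethers and the isolated alkene being stable to aqueous KOH.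

Step 13
Reactants: 20 (2E)-1-[6-hydroxy-2,4-bis(methoxymethoxy)-3-{[(1R)-2,6,6-trimethylcyclohex-2-en-1-yl]methyl}phenyl]-3-[4-(methoxymethoxy)phenyl]prop-2-en-1-one
Product: 22 3-hydroxy-5,7-bis(methoxymethoxy)-2-[4-(methoxymethoxy)phenyl]-6-{[(1R)-2,6,6-trimethylcyclohex-2-en-1-yl]methyl}-4H-chromen-4-one, via dihydroflavonol 21 (not isolated)
Conditions: H2O2 (30% aq., 4 equiv), NaOH (2 M aq., 5 equiv), MeOH, 0 °C to rt
Reagents that add atoms: hydrogen peroxide, OO
Why: Algar–Flynn–Oyamada reaction, in which alkaline peroxide attacks only the electron-poor enone (not the isolated alkene), the free phenoxide closes ring C at C-β (6-endo, O1–C2) to the dihydroflavonol and this is oxidised in the flask to the flavonol; because the only free phenol is the one flanked by the ring C–H, the terpenoid group must end at C6.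

Step 14
Reactants: 22 3-hydroxy-5,7-bis(methoxymethoxy)-2-[4-(methoxymethoxy)phenyl]-6-{[(1R)-2,6,6-trimethylcyclohex-2-en-1-yl]methyl}-4H-chromen-4-one
Product: 23 Ugonin G
Conditions: HCl (1.25 M in MeOH), THF, rt to 40 °C; NaHCO3 quench at full conversion
Reagents that add atoms: none
Why: Acid-catalysed transacetalisation of the three aryl MOM ethers to dimethoxymethane, under conditions used for prenylated flavonoids, should be complete before the trisubstituted alkene is protonated (which would let the 5- or 7-OH add to C2″), and the stereocentre is untouched.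

**Compound list**

1 | phloroglucinol (benzene-1,3,5-triol) | Oc1cc(O)cc(O)c1 | starting material
2 | 3,5-bis(methoxymethoxy)phenol | COCOc1cc(O)cc(OCOC)c1 | intermediate
3 | [3,5-bis(methoxymethoxy)phenoxy]tri(propan-2-yl)silane | COCOc1cc(O[Si](C(C)C)(C(C)C)C(C)C)cc(OCOC)c1 | intermediate
4 | [2,6-bis(methoxymethoxy)-4-{[tri(propan-2-yl)silyl]oxy}phenyl]lithium | [Li]c1c(OCOC)cc(O[Si](C(C)C)(C(C)C)C(C)C)cc1OCOC | intermediate
5 | [3,5-bis(methoxymethoxy)-4-(prop-2-en-1-yl)phenoxy]tri(propan-2-yl)silane | C=CCc1c(OCOC)cc(O[Si](C(C)C)(C(C)C)C(C)C)cc1OCOC | intermediate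
6 | (2E)-4-[2,6-bis(methoxymethoxy)-4-{[tri(propan-2-yl)silyl]oxy}phenyl]-2-methylbut-2-enal | O=C/C(C)=C/Cc1c(OCOC)cc(O[Si](C(C)C)(C(C)C)C(C)C)cc1OCOC | intermediate
7 | (3R,4E)-6-[2,6-bis(methoxymethoxy)-4-{[tri(propan-2-yl)silyl]oxy}phenyl]-4-methylhex-4-en-3-ol | CC[C@@H](O)/C(C)=C/Cc1c(OCOC)cc(O[Si](C(C)C)(C(C)C)C(C)C)cc1OCOC | intermediate
8 | hex-1-en-5-yne | C=CCCC#C | starting material
9 | dimethyl[(1E)-2-methylhexa-1,5-dien-1-yl]alumane | C[Al](C)/C=C(\C)CCC=C | intermediate
10 | (1E)-1-iodo-2-methylhexa-1,5-diene | I/C=C(\C)CCC=C | intermediate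
11 | {3,5-bis(methoxymethoxy)-4-[(2E,4R)-3-methyl-4-{[(1E)-2-methylhexa-1,5-dien-1-yl]oxy}hex-2-en-1-yl]phenoxy}tri(propan-2-yl)silane | CC[C@@H](O/C=C(\C)CCC=C)/C(C)=C/Cc1c(OCOC)cc(O[Si](C(C)C)(C(C)C)C(C)C)cc1OCOC | intermediate
12 | (3S,4E)-3-{[2,6-bis(methoxymethoxy)-4-{[tri(propan-2-yl)silyl]oxy}phenyl]methyl}-2-(but-3-en-1-yl)-2,4-dimethylhept-4-enal (both C2 epimers) | O=CC(C)(CCC=C)[C@@H](Cc1c(OCOC)cc(O[Si](C(C)C)(C(C)C)C(C)C)cc1OCOC)/C(C)=C/CC | intermediate
13 | (2S)-2-{[2,6-bis(methoxymethoxy)-4-{[tri(propan-2-yl)silyl]oxy}phenyl]methyl}-1,3-dimethylcyclohex-3-ene-1-carbaldehyde (both C1 epimers) | O=CC1(C)CCC=C(C)[C@@H]1Cc1c(OCOC)cc(O[Si](C(C)C)(C(C)C)C(C)C)cc1OCOC | intermediate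
14 | {[(2S)-2-{[2,6-bis(methoxymethoxy)-4-{[tri(propan-2-yl)silyl]oxy}phenyl]methyl}-1,3-dimethylcyclohex-3-en-1-yl]methylidene}hydrazine | NN=CC1(C)CCC=C(C)[C@@H]1Cc1c(OCOC)cc(O[Si](C(C)C)(C(C)C)C(C)C)cc1OCOC | intermediate
15 | 3,5-bis(methoxymethoxy)-4-{[(1R)-2,6,6-trimethylcyclohex-2-en-1-yl]methyl}phenol | CC1=CCCC(C)(C)[C@H]1Cc1c(OCOC)cc(O)cc1OCOC | intermediate
16 | 2-bromo-3,5-bis(methoxymethoxy)-4-{[(1R)-2,6,6-trimethylcyclohex-2-en-1-yl]methyl}phenol | CC1=CCCC(C)(C)[C@H]1Cc1c(OCOC)cc(O)c(Br)c1OCOC | intermediate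
17 | lithium 2-lithio-3,5-bis(methoxymethoxy)-4-{[(1R)-2,6,6-trimethylcyclohex-2-en-1-yl]methyl}phenolate | CC1=CCCC(C)(C)[C@H]1Cc1c(OCOC)cc(O[Li])c([Li])c1OCOC | intermediate
18 | 1-[6-hydroxy-2,4-bis(methoxymethoxy)-3-{[(1R)-2,6,6-trimethylcyclohex-2-en-1-yl]methyl}phenyl]ethan-1-one | CC1=CCCC(C)(C)[C@H]1Cc1c(OCOC)cc(O)c(C(C)=O)c1OCOC | intermediate
19 | 4-(methoxymethoxy)benzaldehyde | COCOc1ccc(C=O)cc1 | starting material
20 | (2E)-1-[6-hydroxy-2,4-bis(methoxymethoxy)-3-{[(1R)-2,6,6-trimethylcyclohex-2-en-1-yl]methyl}phenyl]-3-[4-(methoxymethoxy)phenyl]prop-2-en-1-one | CC1=CCCC(C)(C)[C@H]1Cc1c(OCOC)cc(O)c(C(=O)/C=C/c2ccc(OCOC)cc2)c1OCOC | intermediate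
21 | trans-3-hydroxy-5,7-bis(methoxymethoxy)-2-[4-(methoxymethoxy)phenyl]-6-{[(1R)-2,6,6-trimethylcyclohex-2-en-1-yl]methyl}-2,3-dihydro-4H-chromen-4-one (both trans diastereomers) | CC1=CCCC(C)(C)[C@H]1Cc1c(OCOC)cc2OC(c3ccc(OCOC)cc3)C(O)C(=O)c2c1OCOC | intermediate
22 | 3-hydroxy-5,7-bis(methoxymethoxy)-2-[4-(methoxymethoxy)phenyl]-6-{[(1R)-2,6,6-trimethylcyclohex-2-en-1-yl]methyl}-4H-chromen-4-one | CC1=CCCC(C)(C)[C@H]1Cc1c(OCOC)cc2oc(-c3ccc(OCOC)cc3)c(O)c(=O)c2c1OCOC | intermediate
23 | Ugonin G, 3,5,7-trihydroxy-2-(4-hydroxyphenyl)-6-{[(1R)-2,6,6-trimethylcyclohex-2-en-1-yl]methyl}-4H-chromen-4-one | CC1=CCCC(C)(C)[C@H]1Cc1c(O)cc2oc(-c3ccc(O)cc3)c(O)c(=O)c2c1O | target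

**Count and risks**

Total step count: 14. Longest linear sequence: 13 steps (steps 1–5 and 7–14 from phloroglucinol); step 6 is a one-step side branch.

Steps most likely to fail:

Step 7. The C–O coupling of the hindered secondary alkoxide may be slow, the allylic alcohol may ionise or transpose at 120 °C before it is vinylated, or some material may pass through the axial-ethyl chair and erode the ee. The fallback sets out from 7 and makes the same C1″–C6″ bond by an Ireland–Claisen rearrangement. Esterification with 2-methylhex-5-enoic acid (DCC, DMAP, CH2Cl2) would give (3R,4E)-6-[2,6-bis(methoxymethoxy)-4-{[tri(propan-2-yl)silyl]oxy}phenyl]-4-methylhex-4-en-3-yl 2-methylhex-5-enoate F1. LDA and Me3SiCl in THF at −78 °C, then 65 °C, would carry it through its trimethylsilyl ketene acetal F2 (same chair, same chirality transfer) to (3S,4E)-3-{[2,6-bis(methoxymethoxy)-4-{[tri(propan-2-yl)silyl]oxy}phenyl]methyl}-2-(but-3-en-1-yl)-2,4-dimethylhept-4-enoic acid F3. LiAlH4 would give the corresponding hept-4-en-1-ol F4, and Dess–Martin periodinane would come back to the route at aldehyde 12.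

Step 8. The alkylidene formed at the terminal vinyl group may fail to engage the hindered (E)-trisubstituted alkene, so that intermolecular metathesis outruns ring closure. The fallback sets out from 6 and exchanges the ethyl group for a relay arm. Di(pent-4-en-1-yl)zinc F5 (from pent-4-en-1-ylmagnesium bromide and ZnCl2, magnesium salts sequestered with N,N,N′,N′-tetraethylethylenediamine) under the same (+)-MIB catalysis would give (2E,4R)-1-[2,6-bis(methoxymethoxy)-4-{[tri(propan-2-yl)silyl]oxy}phenyl]-3-methylnona-2,8-dien-4-ol F6. The conditions of step 7 would give (3S,4E)-3-{[2,6-bis(methoxymethoxy)-4-{[tri(propan-2-yl)silyl]oxy}phenyl]methyl}-2-(but-3-en-1-yl)-2,4-dimethyldeca-4,9-dienal F7. In F7 the catalyst starts at the unhindered pentenyl terminus, expels cyclopentene and is thereby placed directly on C2″ (relay ring-closing metathesis); closure onto the vinyl group comes back to the route at 13.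

Step 13. The phenoxide may attack C-α in a 5-exo mode, favoured by the ortho alkoxy group that twists the carbonyl out of conjugation, and divert the chalcone toward an aurone. The fallback sets out from 16 and builds ring C without an epoxide. Dianion 17 would be acylated with N-methoxy-N-methyl-3-[4-(methoxymethoxy)phenyl]prop-2-ynamide F8 (from 1-ethynyl-4-(methoxymethoxy)benzene, n-BuLi and N-methoxy-N-methylcarbamoyl chloride) to give 1-[6-hydroxy-2,4-bis(methoxymethoxy)-3-{[(1R)-2,6,6-trimethylcyclohex-2-en-1-yl]methyl}phenyl]-3-[4-(methoxymethoxy)phenyl]prop-2-yn-1-one F9. Et2NH in EtOH (conjugate addition to an enaminone, then 6-endo addition–elimination) would give 5,7-bis(methoxymethoxy)-2-[4-(methoxymethoxy)phenyl]-6-{[(1R)-2,6,6-trimethylcyclohex-2-en-1-yl]methyl}-4H-chromen-4-one F10. C3 lithiation with LDA at −78 °C, trapping with B(OMe)3 and oxidation with H2O2 would come back to the route at 22.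

Further compounds
F1 | step 7 | (3R,4E)-6-[2,6-bis(methoxymethoxy)-4-{[tri(propan-2-yl)silyl]oxy}phenyl]-4-methylhex-4-en-3-yl 2-methylhex-5-enoate | CC[C@@H](OC(=O)C(C)CCC=C)/C(C)=C/Cc1c(OCOC)cc(O[Si](C(C)C)(C(C)C)C(C)C)cc1OCOC
F2 | step 7 | trimethylsilyl ketene acetal of F1 (E/Z mixture) | CC[C@@H](OC(O[Si](C)(C)C)=C(C)CCC=C)/C(C)=C/Cc1c(OCOC)cc(O[Si](C(C)C)(C(C)C)C(C)C)cc1OCOC
F3 | step 7 | (3S,4E)-3-{[2,6-bis(methoxymethoxy)-4-{[tri(propan-2-yl)silyl]oxy}phenyl]methyl}-2-(but-3-en-1-yl)-2,4-dimethylhept-4-enoic acid (both C2 epimers) | OC(=O)C(C)(CCC=C)[C@@H](Cc1c(OCOC)cc(O[Si](C(C)C)(C(C)C)C(C)C)cc1OCOC)/C(C)=C/CC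
F4 | step 7 | (3S,4E)-3-{[2,6-bis(methoxymethoxy)-4-{[tri(propan-2-yl)silyl]oxy}phenyl]methyl}-2-(but-3-en-1-yl)-2,4-dimethylhept-4-en-1-ol (both C2 epimers) | OCC(C)(CCC=C)[C@@H](Cc1c(OCOC)cc(O[Si](C(C)C)(C(C)C)C(C)C)cc1OCOC)/C(C)=C/CC
F5 | step 8 | di(pent-4-en-1-yl)zinc | C=CCCC[Zn]CCCC=C
F6 | step 8 | (2E,4R)-1-[2,6-bis(methoxymethoxy)-4-{[tri(propan-2-yl)silyl]oxy}phenyl]-3-methylnona-2,8-dien-4-ol | C=CCCC[C@@H](O)/C(C)=C/Cc1c(OCOC)cc(O[Si](C(C)C)(C(C)C)C(C)C)cc1OCOC
F7 | step 8 | (3S,4E)-3-{[2,6-bis(methoxymethoxy)-4-{[tri(propan-2-yl)silyl]oxy}phenyl]methyl}-2-(but-3-en-1-yl)-2,4-dimethyldeca-4,9-dienal (both C2 epimers) | O=CC(C)(CCC=C)[C@@H](Cc1c(OCOC)cc(O[Si](C(C)C)(C(C)C)C(C)C)cc1OCOC)/C(C)=C/CCCC=C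
F8 | step 13 | N-methoxy-N-methyl-3-[4-(methoxymethoxy)phenyl]prop-2-ynamide | CON(C)C(=O)C#Cc1ccc(OCOC)cc1
F9 | step 13 | 1-[6-hydroxy-2,4-bis(methoxymethoxy)-3-{[(1R)-2,6,6-trimethylcyclohex-2-en-1-yl]methyl}phenyl]-3-[4-(methoxymethoxy)phenyl]prop-2-yn-1-one | CC1=CCCC(C)(C)[C@H]1Cc1c(OCOC)cc(O)c(C(=O)C#Cc2ccc(OCOC)cc2)c1OCOC
F10 | step 13 | 5,7-bis(methoxymethoxy)-2-[4-(methoxymethoxy)phenyl]-6-{[(1R)-2,6,6-trimethylcyclohex-2-en-1-yl]methyl}-4H-chromen-4-one | CC1=CCCC(C)(C)[C@H]1Cc1c(OCOC)cc2oc(-c3ccc(OCOC)cc3)cc(=O)c2c1OCOC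
A1 | direct plan | diethyl (1R)-2,4,4-trimethylcyclohex-2-en-1-yl phosphate | CC1=CC(C)(C)CC[C@H]1OP(=O)(OCC)OCC
A2 | direct plan | 2-{[(1R)-2,6,6-trimethylcyclohex-2-en-1-yl]methyl}-4,4,5,5-tetramethyl-1,3,2-dioxaborolane | CC1=CCCC(C)(C)[C@H]1CB2OC(C)(C)C(C)(C)O2
A3 | direct plan | 6-iodo-3,5,7-tris(methoxymethoxy)-2-[4-(methoxymethoxy)phenyl]-4H-chromen-4-one | COCOc1ccc(cc1)-c1oc2cc(OCOC)c(I)c(OCOC)c2c(=O)c1OCOC
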